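## Analysis of the target

The target (20) consists of two benzene rings joined by one ether oxygen. Ring A is a methyl benzoate numbered C1 (CO2Me), C2 (O-prenyl), C3 (H), C4 (CH3), C5 (H), C6 (O-aryl). Ring B is numbered C1' (ether oxygen), C2' (CH2OH), C3' (H), C4' (OMe), C5' (H), C6' (OMe). There is no stereocentre, and the only alkene carries two identical methyl groups, so no configuration has to be set. The difficulty is constitutional: the ether oxygen joins C6, which has the ester beside it, to C1', which is flanked on both sides, so the C–O bond is tri-ortho-substituted between two electron-rich rings. Ring A carries three contiguous substituents (C6–O, C1–C, C2–O); the ester is buried between two oxygens, and those two oxygens must be told apart. The sensitive groups are the prenyl ether (acid, heat, electrophiles), the benzylic alcohol on an electron-rich ring, and the methyl ester, which must survive while the C2' carbon is brought to the alcohol level. The feature that invites the strategy is the adjacent pair C6 (heteroatom) and C1 (carbon) with the C2 oxygen next to it. This is the pattern left when a nucleophile and an electrophile add across an aryne whose triple bond lies between C1 and C6 and whose alkoxy group sits on C2.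

## Retrosynthetic reasoning

The last change is placed at the carbon on C2'. Its two C–H bonds are taken back to the formyl group of 19. An aldehyde tolerates the Lewis acid and the alkylation that precede it, a benzylic alcohol would not, and it can be reduced without touching the hindered ester on C1.

Next the O–CH2 bond of the prenyl ether on C2 is cut, giving phenol 18, and the O–H of 18 is traced to the O–CH3 of 17. The prenyl group is not carried through the key step: an allylic ether with two allylic methyl groups next to an aryne carbon has an intramolecular ene pathway open to it. A methoxy group is inert there, is the classical directing group for aryne additions, and in 17 it is the only methyl ether ortho to an ester carbonyl, so chelation can select it.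

The key disconnection cuts two bonds of ring A at once: C6–O (the diaryl ether) and C1–C (the carboxyl carbon). The ester of 17 comes from carboxylate 15, and 15 from aryl anion 14. Anion 14 comes from addition of phenoxide 12 (from phenol 11) to aryne 13, which is released from silyl triflate 8. The cut is made here because the two bonds sit on adjacent carbons with the C2 oxygen beside them, which fixes the direction of addition. What is gained is that the most hindered bond of the molecule and the buried carboxyl carbon arise together from two simple phenols and a one-carbon electrophile. The forward reaction has to add 12 at C6 and not at C1, and has to trap 14 with the one-carbon electrophile before any proton reaches it. The formyl carbon is masked as the acetal of 16 during this step.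

Silyl triflate 8 is cut at its C–Si and O–S bonds. Both go back to carbamate 6 and, through directed ortho-metalation of carbamate 2 at the carbon between its two oxygens, to phenol 1. This carbon is the only one flanked by both directing groups, so the silicon is placed exactly where C1 of ring A will be.

Phenol 11 is cut at the acetal C–O bonds to aldehyde 10, and 10 at the C–C bond of the formyl group to phenol 9. Phenol 9 has one free ortho position and a blocked para position, so the formyl group can only enter at the future C2'.

## Alternatives that were turned down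

Alternative 1: the textbook disconnection cuts only the O–C1' bond. The forward key step is a copper-catalysed Ullmann coupling of phenol A1 with aryl bromide A2, which would give 19 directly, and one reduction then gives 20. It is about four steps and therefore shorter than the chosen route. It was turned down as the main line for three reasons:
- The phenol of A1 is hydrogen-bonded to its ester and can bind copper as a salicylate.
- The bromide of A2 is flanked on both sides and carries a para methoxy group that slows both oxidative addition and addition–elimination.
- The base and temperature needed put the formyl group and the prenyl ether at risk, and the step creates none of the ring A substitution pattern.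

It is kept, in a methoxy variant, as the fallback for step 6.

Alternative 2: the biosynthesis-like disconnection traces the diaryl ether to benzophenone A3, in which C1' is bonded to the carbon that later becomes the ester carbon on C1. The forward key steps are a one-electron oxidative phenol coupling that forms the C1'–O bond and closes the racemic spirodienone A4, then methanolysis that cleaves the bond between the ketone carbon and C1' to give diaryl ether A5. It was turned down for these reasons:
- A3 needs acylation of ring A at the carbon between its two hydroxyl groups, which is not the innate site.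
- The coupling needs a free hydroxyl on C4' that the target carries as a methyl ether.
- A5 then requires methylation of one phenol beside another and reduction of one of two methyl esters.
- The sequence would exceed twelve steps.

Alternative 3: ring A is made from another ring. Pyrone A7, reached from pyrone tosylate A6 and phenol 11 by addition–elimination, would undergo Diels–Alder reaction with a ketene acetal and lose CO2 and an alcohol to give 16. It was turned down for these reasons:
- The aryloxy group of A7 sits on C4 of the pyrone, β to two carbonyl groups. A nucleophilic dienophile is expected to add there and expel the phenoxide rather than bond to C6.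
- The C4 oxygen lowers the electrophilicity of the diene.
- A6 and A7 cost as many steps as silyl triflate 8, so nothing is saved.

Key step: step 6

Remark: 1 and 9 are taken as purchasable; the target has no stereocentre and no stereogenic alkene, so no configuration has to be set or checked.

## Steps

Step 1
Reactants: 1 3-methoxy-5-methylphenol
Product: 2 3-methoxy-5-methylphenyl N-(propan-2-yl)carbamate
Conditions: i-PrNCO, Et3N (cat.), CH2Cl2, rt
Reagents that add atoms: isopropyl isocyanate CC(C)N=C=O
Why: Base-catalysed addition of the phenol to the isocyanate (carbamoylation); the N–H carbamate is chosen because it directs ortho-metalation and can later be removed by mild base.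

Step 2
Reactants: 2 3-methoxy-5-methylphenyl N-(propan-2-yl)carbamate
Product: 6 3-methoxy-5-methyl-2-(trimethylsilyl)phenyl N-(propan-2-yl)carbamate, via N-silyl carbamate 3 (not isolated), via aryllithium 4 (not isolated), via N-silyl C-silyl carbamate 5 (not isolated)
Conditions: TBSOTf, TMEDA, Et2O, 0 °C to rt; n-BuLi, TMEDA, −78 °C; TMSCl, −78 °C to rt; aq. NaHSO4
Reagents that add atoms: chlorotrimethylsilane C[Si](C)(C)Cl
Why: In situ N-silylation (3) masks the N–H; the carbamate and methoxy groups then cooperate in directed ortho-metalation at the only carbon between them (4), TMSCl silylates it (5), and the N–Si bond is hydrolysed in the acidic work-up. This is the standard sequence for the analogue that lacks the ring methyl group.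

Step 3
Reactants: 6 3-methoxy-5-methyl-2-(trimethylsilyl)phenyl N-(propan-2-yl)carbamate
Product: 8 3-methoxy-5-methyl-2-(trimethylsilyl)phenyl trifluoromethanesulfonate, via silylphenol 7 (not isolated)
Conditions: DBU, Et2NH, MeCN, 40 °C; then PhNTf2, rt
Reagents that add atoms: N-phenylbis(trifluoromethanesulfonimide) O=S(=O)(N(c1ccccc1)S(=O)(=O)C(F)(F)F)C(F)(F)F
Why: DBU deprotonates the N–H and the carbamate fragments by E1cB to the phenoxide of 7 and isopropyl isocyanate, which Et2NH scavenges as a urea; PhNTf2 then triflates the hindered phenoxide under conditions mild enough to keep the C–Si bond.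

Step 4
Reactants: 9 2,4-dimethoxyphenol
Product: 10 2-hydroxy-3,5-dimethoxybenzaldehyde
Conditions: MgCl2, Et3N, (CH2O)n, MeCN, reflux; aq. HCl
Reagents that add atoms: paraformaldehyde (as formaldehyde) C=O
Why: Magnesium-mediated ortho-formylation (Casnati–Skattebøl reaction): the magnesium phenoxide delivers formaldehyde to the only free ortho position and a second formaldehyde oxidises the benzylic alkoxide by hydride transfer; the para position is blocked by methoxy.

Step 5
Reactants: 10 2-hydroxy-3,5-dimethoxybenzaldehyde
Product: 11 2-(5,5-dimethyl-1,3-dioxan-2-yl)-4,6-dimethoxyphenol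
Conditions: 2,2-dimethylpropane-1,3-diol, p-TsOH (cat.), toluene, reflux, Dean–Stark; Et3N quench
Reagents that add atoms: 2,2-dimethylpropane-1,3-diol CC(C)(CO)CO
Why: Acid-catalysed acetalisation with azeotropic removal of water; the six-membered acetal should survive base, fluoride and the aryl anion of step 6, whereas a free formyl group would capture that anion intramolecularly.

Step 6
Reactants: 11 2-(5,5-dimethyl-1,3-dioxan-2-yl)-4,6-dimethoxyphenol; 8 3-methoxy-5-methyl-2-(trimethylsilyl)phenyl trifluoromethanesulfonate
Product: 17 methyl 2-(2-formyl-4,6-dimethoxyphenoxy)-6-methoxy-4-methylbenzoate, via potassium phenoxide 12 (not isolated), via aryne 13 (not isolated), via arylpotassium 14 (not isolated), via potassium benzoate 15 (not isolated), via acetal ester 16 (not isolated)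
Conditions: 11 (1.5 equiv), KH, THF, 0 °C; KF, 18-crown-6, CO2 (1 atm), slow addition of 8, 0 °C to rt; MeI, DMF, rt; 1 M HCl, THF, rt
Reagents that add atoms: carbon dioxide O=C=O; iodomethane CI; water O
Why: Proposed new method: fluoride attacks silicon of 8, triflate leaves and aryne 13 forms; its C2 methoxy group, beside the triple bond, withdraws σ-density and flattens the distal aryne carbon C6, so phenoxide 12 adds at C6 and the charge of 14 develops at C1 next to the methoxy oxygen. Dissolved CO2 then carboxylates C1 to give 15, MeI O-methylates the carboxylate to 16, and the acidic work-up hydrolyses the acetal to aldehyde 17. The closest known reaction types are the fluoride-induced O-arylation of phenols with 2-silylaryl triflates and the three-component coupling of arynes, amines and CO2 to anthranilic acids; the new element is a phenoxide as the nucleophile of the carboxylative coupling. No ring is closed and no stereocentre is formed. The regiochemistry of addition is secured by the methoxy group (aryne distortion and inductive stabilisation of the 2,6-dioxygenated aryl anion) and by the bulk of 12. O-arylation rather than C-arylation is secured because both ortho positions and the para position of 12 are substituted. Carboxylation rather than protonation of 14 is secured by complete deprotonation of 11 with KH, an aprotic medium and saturation with CO2. The excess of 12 should keep the hindered carboxylate 15 from competing for the aryne.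

Step 7
Reactants: 17 methyl 2-(2-formyl-4,6-dimethoxyphenoxy)-6-methoxy-4-methylbenzoate
Product: 18 methyl 2-(2-formyl-4,6-dimethoxyphenoxy)-6-hydroxy-4-methylbenzoate
Conditions: BCl3, CH2Cl2, −78 °C to 0 °C; H2O
Reagents that add atoms: none
Why: Chelation-controlled ether cleavage: BCl3 binds the ester carbonyl and the C2 methoxy oxygen in a six-membered chelate and chloride removes that methyl group; the two ring B methoxy groups have no carbonyl beside them (the formyl group on C2' is flanked by the ether oxygen and by C3'–H) and should stay.

Step 8
Reactants: 18 methyl 2-(2-formyl-4,6-dimethoxyphenoxy)-6-hydroxy-4-methylbenzoate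
Product: 19 methyl 2-(2-formyl-4,6-dimethoxyphenoxy)-4-methyl-6-[(3-methylbut-2-en-1-yl)oxy]benzoate
Conditions: prenyl bromide, K2CO3, DMF, rt to 40 °C
Reagents that add atoms: 1-bromo-3-methylbut-2-ene CC(C)=CCBr
Why: Williamson etherification; the phenoxide is the only nucleophile present, the formyl group is inert to K2CO3 in DMF, and a dipolar aprotic solvent favours O-alkylation.

Step 9
Reactants: 19 methyl 2-(2-formyl-4,6-dimethoxyphenoxy)-4-methyl-6-[(3-methylbut-2-en-1-yl)oxy]benzoate
Product: 20 methyl 2-[2-(hydroxymethyl)-4,6-dimethoxyphenoxy]-4-methyl-6-[(3-methylbut-2-en-1-yl)oxy]benzoate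
Conditions: NaBH4, MeOH/THF, 0 °C
Reagents that add atoms: none
Why: Chemoselective hydride reduction: the aldehyde should react at 0 °C, while the methyl ester (flanked by two ortho oxygens) and the trisubstituted alkene should not.

## Compound list

1 | 3-methoxy-5-methylphenol | COc1cc(C)cc(O)c1 | starting material
2 | 3-methoxy-5-methylphenyl N-(propan-2-yl)carbamate | COc1cc(C)cc(OC(=O)NC(C)C)c1 | intermediate
3 | 3-methoxy-5-methylphenyl N-[tert-butyl(dimethyl)silyl]-N-(propan-2-yl)carbamate | COc1cc(C)cc(OC(=O)N(C(C)C)[Si](C)(C)C(C)(C)C)c1 | intermediate
4 | [2-({[tert-butyl(dimethyl)silyl](propan-2-yl)carbamoyl}oxy)-6-methoxy-4-methylphenyl]lithium | COc1cc(C)cc(OC(=O)N(C(C)C)[Si](C)(C)C(C)(C)C)c1[Li] | intermediate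
5 | 3-methoxy-5-methyl-2-(trimethylsilyl)phenyl N-[tert-butyl(dimethyl)silyl]-N-(propan-2-yl)carbamate | COc1cc(C)cc(OC(=O)N(C(C)C)[Si](C)(C)C(C)(C)C)c1[Si](C)(C)C | intermediate
6 | 3-methoxy-5-methyl-2-(trimethylsilyl)phenyl N-(propan-2-yl)carbamate | COc1cc(C)cc(OC(=O)NC(C)C)c1[Si](C)(C)C | intermediate
7 | 3-methoxy-5-methyl-2-(trimethylsilyl)phenol | COc1cc(C)cc(O)c1[Si](C)(C)C | intermediate
8 | 3-methoxy-5-methyl-2-(trimethylsilyl)phenyl trifluoromethanesulfonate | COc1cc(C)cc(OS(=O)(=O)C(F)(F)F)c1[Si](C)(C)C | intermediate
9 | 2,4-dimethoxyphenol | COc1ccc(O)c(OC)c1 | starting material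
10 | 2-hydroxy-3,5-dimethoxybenzaldehyde | COc1cc(OC)c(O)c(C=O)c1 | intermediate
11 | 2-(5,5-dimethyl-1,3-dioxan-2-yl)-4,6-dimethoxyphenol | COc1cc(OC)c(O)c(C2OCC(C)(C)CO2)c1 | intermediate
12 | potassium 2-(5,5-dimethyl-1,3-dioxan-2-yl)-4,6-dimethoxyphenolate | COc1cc(OC)c([O-])c(C2OCC(C)(C)CO2)c1.[K+] | intermediate
13 | 3-methoxy-5-methylbenzyne (1,2-didehydro-3-methoxy-5-methylbenzene) | COC1=CC(C)=CC#C1 | intermediate
14 | {2-[2-(5,5-dimethyl-1,3-dioxan-2-yl)-4,6-dimethoxyphenoxy]-6-methoxy-4-methylphenyl}potassium | COc1cc(C)cc(Oc2c(C3OCC(C)(C)CO3)cc(OC)cc2OC)c1[K] | intermediate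
15 | potassium 2-[2-(5,5-dimethyl-1,3-dioxan-2-yl)-4,6-dimethoxyphenoxy]-6-methoxy-4-methylbenzoate | COc1cc(C)cc(Oc2c(C3OCC(C)(C)CO3)cc(OC)cc2OC)c1C(=O)[O-].[K+] | intermediate
16 | methyl 2-[2-(5,5-dimethyl-1,3-dioxan-2-yl)-4,6-dimethoxyphenoxy]-6-methoxy-4-methylbenzoate | COC(=O)c1c(OC)cc(C)cc1Oc1c(C2OCC(C)(C)CO2)cc(OC)cc1OC | intermediate
17 | methyl 2-(2-formyl-4,6-dimethoxyphenoxy)-6-methoxy-4-methylbenzoate | COC(=O)c1c(OC)cc(C)cc1Oc1c(C=O)cc(OC)cc1OC | intermediate
18 | methyl 2-(2-formyl-4,6-dimethoxyphenoxy)-6-hydroxy-4-methylbenzoate | COC(=O)c1c(O)cc(C)cc1Oc1c(C=O)cc(OC)cc1OC | intermediate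
19 | methyl 2-(2-formyl-4,6-dimethoxyphenoxy)-4-methyl-6-[(3-methylbut-2-en-1-yl)oxy]benzoate | COC(=O)c1c(OCC=C(C)C)cc(C)cc1Oc1c(C=O)cc(OC)cc1OC | intermediate
20 | methyl 2-[2-(hydroxymethyl)-4,6-dimethoxyphenoxy]-4-methyl-6-[(3-methylbut-2-en-1-yl)oxy]benzoate | COC(=O)c1c(OCC=C(C)C)cc(C)cc1Oc1c(CO)cc(OC)cc1OC | target

## Step count and least certain steps

Total step count: 9 (two branches, steps 1–3 and steps 4–5, joined in step 6). Longest linear sequence: 7 steps (1, 2, 3, 6, 7, 8, 9).

**Step 6 (key step, proposed new method).** Three processes are the most likely to go wrong: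
- Protonation of aryl anion 14 before carboxylation, by traces of unreacted phenol or moisture, would give the C1–H diaryl ether.
- Carbonation of phenoxide 12 by CO2 would lower its nucleophilicity and could divert aryne 13 to attack by the carbonate oxygen, followed by acyl transfer.
- Further arylation of carboxylate 15 by 13 is possible.

The fallback uses known chemistry, sets out from 2 and comes back to the route at 17. Carbamate 2 is N-silylated and lithiated exactly as in step 2 (through 3 and 4). Aryllithium 4 is quenched with methyl chloroformate instead of TMSCl to give methyl 2-({[tert-butyl(dimethyl)silyl](propan-2-yl)carbamoyl}oxy)-6-methoxy-4-methylbenzoate F1. The aqueous NaHSO4 work-up removes the N-silyl group and gives methyl 2-methoxy-4-methyl-6-{[(propan-2-yl)carbamoyl]oxy}benzoate F2. DBU and Et2NH in MeCN at 40 °C remove the carbamate and give methyl 2-hydroxy-6-methoxy-4-methylbenzoate F3. Ullmann coupling of F3 with 2-bromo-3,5-dimethoxybenzaldehyde A2 (CuI, N,N-dimethylglycine, Cs2CO3, dioxane, 90–100 °C) forms the O–C1' bond and gives 17. This gives up the aryne and builds the C1 carbon by directed ortho-metalation instead.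

**Step 2.** Incomplete N-silylation would leave an N–H that consumes the base. The lithiated carbamate 4 can also undergo a 1,3 O-to-C carbamoyl shift (anionic ortho-Fries rearrangement) if it warms before silylation. The fallback sets out from 1 and comes back at 8, using a tertiary carbamate and a reductive cleavage. Diethylcarbamoyl chloride and K2CO3 in MeCN convert 1 into 3-methoxy-5-methylphenyl N,N-diethylcarbamate F4. s-BuLi/TMEDA in THF at −78 °C followed by TMSCl at that temperature gives 3-methoxy-5-methyl-2-(trimethylsilyl)phenyl N,N-diethylcarbamate F5. LiAlH4 in THF cleaves the carbamate to 7, which is isolated in this variant, and Tf2O with pyridine in CH2Cl2 gives 8.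

**Step 5.** The acetal of an electron-rich, hydrogen-bonded salicylaldehyde may form incompletely or be lost on handling. Free aldehyde would then enter step 6 and trap the aryl anion intramolecularly. The fallback sets out from 10 and comes back at 17, carrying the carbon at the alcohol level through the key step. NaBH4 reduces 10 to 2-(hydroxymethyl)-4,6-dimethoxyphenol F6. TIPSCl and imidazole silylate the primary alcohol in preference to the doubly flanked phenol and give 2,4-dimethoxy-6-({[tri(propan-2-yl)silyl]oxy}methyl)phenol F7. F7 takes the place of 11 in step 6 (neutral work-up) and gives methyl 2-[2,4-dimethoxy-6-({[tri(propan-2-yl)silyl]oxy}methyl)phenoxy]-6-methoxy-4-methylbenzoate F8. TBAF gives methyl 2-[2-(hydroxymethyl)-4,6-dimethoxyphenoxy]-6-methoxy-4-methylbenzoate F9, and MnO2 in CH2Cl2 oxidises the benzylic alcohol to 17.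

**Step 8.** The phenoxide of 18 is hydrogen-bonded to the ester and flanked by it, so alkylation may be slow. This leaves time for decomposition of the allylic bromide and for C-alkylation of ring A. The fallback sets out from 18 and comes back at 19 without a new compound. A Mitsunobu reaction with 3-methylbut-2-en-1-ol, PPh3 and DIAD in THF activates the alcohol instead of relying on displacement of a halide by the phenoxide.

## Further compounds

F1 | step 6 | methyl 2-({[tert-butyl(dimethyl)silyl](propan-2-yl)carbamoyl}oxy)-6-methoxy-4-methylbenzoate | COC(=O)c1c(OC)cc(C)cc1OC(=O)N(C(C)C)[Si](C)(C)C(C)(C)C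
F2 | step 6 | methyl 2-methoxy-4-methyl-6-{[(propan-2-yl)carbamoyl]oxy}benzoate | COC(=O)c1c(OC)cc(C)cc1OC(=O)NC(C)C
F3 | step 6 | methyl 2-hydroxy-6-methoxy-4-methylbenzoate | COC(=O)c1c(O)cc(C)cc1OC
F4 | step 2 | 3-methoxy-5-methylphenyl N,N-diethylcarbamate | CCN(CC)C(=O)Oc1cc(C)cc(OC)c1
F5 | step 2 | 3-methoxy-5-methyl-2-(trimethylsilyl)phenyl N,N-diethylcarbamate | CCN(CC)C(=O)Oc1cc(C)cc(OC)c1[Si](C)(C)C
F6 | step 5 | 2-(hydroxymethyl)-4,6-dimethoxyphenol | COc1cc(OC)c(O)c(CO)c1
F7 | step 5 | 2,4-dimethoxy-6-({[tri(propan-2-yl)silyl]oxy}methyl)phenol | COc1cc(OC)c(O)c(CO[Si](C(C)C)(C(C)C)C(C)C)c1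
F8 | step 5 | methyl 2-[2,4-dimethoxy-6-({[tri(propan-2-yl)silyl]oxy}methyl)phenoxy]-6-methoxy-4-methylbenzoate | COC(=O)c1c(OC)cc(C)cc1Oc1c(CO[Si](C(C)C)(C(C)C)C(C)C)cc(OC)cc1OC
F9 | step 5 | methyl 2-[2-(hydroxymethyl)-4,6-dimethoxyphenoxy]-6-methoxy-4-methylbenzoate | COC(=O)c1c(OC)cc(C)cc1Oc1c(CO)cc(OC)cc1OC
F0 | step 8 | none | none
A1 | alternative 1 | methyl 2-hydroxy-4-methyl-6-[(3-methylbut-2-en-1-yl)oxy]benzoate | COC(=O)c1c(O)cc(C)cc1OCC=C(C)C
A2 | alternative 1 | 2-bromo-3,5-dimethoxybenzaldehyde | COc1cc(OC)c(Br)c(C=O)c1
A3 | alternative 2 | methyl 2-(2,6-dihydroxy-4-methylbenzoyl)-5-hydroxy-3-methoxybenzoate | COC(=O)c1cc(O)cc(OC)c1C(=O)c1c(O)cc(C)cc1O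
A4 | alternative 2 | methyl 4-hydroxy-6'-methoxy-6-methyl-3,4'-dioxo-3H-spiro[1-benzofuran-2,1'-cyclohexa[2,5]diene]-2'-carboxylate (racemic) | COC(=O)C1=CC(=O)C=C(OC)C12Oc1cc(C)cc(O)c1C2=O
A5 | alternative 2 | methyl 2-hydroxy-6-[4-hydroxy-2-methoxy-6-(methoxycarbonyl)phenoxy]-4-methylbenzoate | COC(=O)c1c(O)cc(C)cc1Oc1c(C(=O)OC)cc(O)cc1OC
A6 | alternative 3 | methyl 6-methyl-4-{[(4-methylphenyl)sulfonyl]oxy}-2-oxo-2H-pyran-3-carboxylate | COC(=O)C1=C(OS(=O)(=O)c2ccc(C)cc2)C=C(C)OC1=O
A7 | alternative 3 | methyl 4-[2-(5,5-dimethyl-1,3-dioxan-2-yl)-4,6-dimethoxyphenoxy]-6-methyl-2-oxo-2H-pyran-3-carboxylate | COC(=O)C1=C(Oc2c(C3OCC(C)(C)CO3)cc(OC)cc2OC)C=C(C)OC1=O
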